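The cyclohexene (C3a–C4–C5=C6–C7–C7a, benzofuranone numbering) is opened at two bonds: C3a–C4, the homoallylic carbinol bond beside the exocyclic C3=CH2 of the α-methylene lactone (an allylboration retron), and the tetrasubstituted ring alkene C5=C6 (a metathesis retron). In one flask a butenolide allylboronate carrying a 2-methylallyl group at C7a adds to a citronellal-derived 2-alkylacrolein and the resulting diene is ring-closed, which sets C3a and C4. Because this addition occurs anti to the C7a branch, the (S)-butenolide is used; C7a is inverted at the end by lactone opening and Mitsunobu relactonisation.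

Key step: step 10

Remark: atom labels follow the 3a,4,7,7a-tetrahydro-1-benzofuran-2(3H)-one skeleton of the target (O1, C2=O, C3=CH2, C3a, C4–O, C5, C6–CH3, C7, C7a–O1) and are kept for the corresponding atoms of all intermediates.

Step 1
Reactants: 1 acrolein; 2 (2-methylallyl)magnesium chloride
Product: 4 (3S)-5-methylhexa-1,5-dien-3-ol, via B-methallyldiisopinocampheylborane 3 (not isolated)
Conditions: (−)-B-methoxydiisopinocampheylborane [from (+)-α-pinene], Et2O, 0 °C to rt; then 1, −78 °C; NaOH, H2O2, rt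
Reagents that add atoms: none
Why: Brown allylboration through a six-membered chair transition state, in which the isopinocampheyl groups should expose the aldehyde face leading to the (S)-carbinol (the sense established for aldehydes whose substituent outranks the allyl CH2, such as benzaldehyde).

Step 2
Reactants: 4 (3S)-5-methylhexa-1,5-dien-3-ol; 5 2-(bromomethyl)prop-2-enoic acid
Product: 6 (3S)-5-methylhexa-1,5-dien-3-yl 2-(bromomethyl)prop-2-enoate
Conditions: DCC, DMAP (5 mol %), CH2Cl2, −10 °C
Reagents that add atoms: none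
Why: Steglich esterification at oxygen, so the carbinol configuration is retained; cold conditions and little DMAP should spare the allylic bromide.

Step 3
Reactants: 6 (3S)-5-methylhexa-1,5-dien-3-yl 2-(bromomethyl)prop-2-enoate
Product: 7 (5S)-3-(bromomethyl)-5-(2-methylprop-2-enyl)furan-2(5H)-one
Conditions: second-generation Grubbs catalyst (5 mol %), CH2Cl2 (5 mM), 40 °C
Reagents that add atoms: none
Why: Ring-closing metathesis: the Ru carbene loads on the monosubstituted vinyl group and closes the five-membered butenolide onto the acrylate olefin, whereas the six-membered closure between the two 1,1-disubstituted olefins should be far slower; the carbinol centre (later C7a) is not touched.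

Step 4
Reactants: 7 (5S)-3-(bromomethyl)-5-(2-methylprop-2-enyl)furan-2(5H)-one
Product: 8 (5S)-5-(2-methylprop-2-enyl)-3-[(4,4,5,5-tetramethyl-1,3,2-dioxaborolan-2-yl)methyl]furan-2(5H)-one
Conditions: B2pin2, Pd2(dba)3 (2.5 mol %), THF, 50 °C
Reagents that add atoms: bis(pinacolato)diboron, CC1(C)OB(OC1(C)C)B1OC(C)(C)C(C)(C)O1
Why: Miyaura-type borylation of an allylic bromide (oxidative addition to zerovalent palladium, transmetalation with the diboron, C–B bond formation at the unhindered CH2 terminus of the π-allyl complex), which keeps the conjugated butenolide and leaves C7a unchanged.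

Step 5
Reactants: 9 (S)-citronellal
Product: 10 (6S)-8,8-dimethoxy-2,6-dimethyloct-2-ene
Conditions: HC(OMe)3, p-TsOH (1 mol %), MeOH, rt
Reagents that add atoms: trimethyl orthoformate, COC(OC)OC
Why: Acid-catalysed acetalisation masks the aldehyde for the ozonolysis; the stereocentre is not enolisable.

Step 6
Reactants: 10 (6S)-8,8-dimethoxy-2,6-dimethyloct-2-ene
Product: 12 (4S)-6,6-dimethoxy-4-methylhexan-1-ol, via (4S)-6,6-dimethoxy-4-methylhexanal 11 (not isolated)
Conditions: O3, CH2Cl2–MeOH, −78 °C; then NaBH4, −78 °C to rt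
Reagents that add atoms: ozone, [O-][O+]=O
Why: Ozonolysis (Criegee mechanism) of the only, electron-rich alkene followed by borohydride reduction of the peroxidic intermediates and of aldehyde 11 gives the primary alcohol; the acetal is inert.

Step 7
Reactants: 12 (4S)-6,6-dimethoxy-4-methylhexan-1-ol
Product: 13 (4S)-6,6-dimethoxy-4-methylhexyl 2-methylpropanoate
Conditions: i-PrCOCl, pyridine, DMAP (cat.), CH2Cl2, 0 °C
Reagents that add atoms: isobutyryl chloride, CC(C)C(=O)Cl
Why: DMAP-catalysed nucleophilic acyl substitution installs the side-chain isobutyrate that is carried to the target.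

Step 8
Reactants: 13 (4S)-6,6-dimethoxy-4-methylhexyl 2-methylpropanoate
Product: 14 (4S)-4-methyl-6-oxohexyl 2-methylpropanoate
Conditions: AcOH–H2O (4:1), rt
Reagents that add atoms: water, O
Why: Acid-catalysed acetal hydrolysis via the oxocarbenium ion frees the aldehyde without touching the ester.

Step 9
Reactants: 14 (4S)-4-methyl-6-oxohexyl 2-methylpropanoate
Product: 15 (4S)-5-formyl-4-methylhex-5-enyl 2-methylpropanoate
Conditions: 37% aq. HCHO, pyrrolidine (10 mol %), EtCO2H (10 mol %), i-PrOH, 45 °C
Reagents that add atoms: formaldehyde, C=O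
Why: Organocatalytic α-methylenation (Mannich condensation of the pyrrolidine enamine with formaldehyde, then elimination of the amine) gives the 2-alkylacrolein; the buffered medium should avoid γ-deprotonation at the stereocentre.

Step 10
Reactants: 8 (5S)-5-(2-methylprop-2-enyl)-3-[(4,4,5,5-tetramethyl-1,3,2-dioxaborolan-2-yl)methyl]furan-2(5H)-one; 15 (4S)-5-formyl-4-methylhex-5-enyl 2-methylpropanoate
Product: 17 (4S)-4-[(3aS,4S,7aS)-4-hydroxy-6-methyl-3-methylidene-2-oxo-2,3,3a,4,7,7a-hexahydro-1-benzofuran-5-yl]pentyl 2-methylpropanoate, via open-chain pinacol borate 16 (not isolated)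
Conditions: Sc(OTf)3 (10 mol %), toluene, −40 to 0 °C; then, same flask, toluene to 5 mM, di-o-tolyl analogue of the second-generation Hoveyda–Grubbs catalyst (10 mol %), 80 °C, Ar sparge; aq. NaHCO3
Reagents that add atoms: none
Why: Sc(OTf)3 activates boronate 8, which adds to aldehyde 15 through a closed six-membered chair (Zimmerman–Traxler) transition state with allyl transposition (SE2′), forming C3a–C4 and turning the endocyclic butenolide alkene into the exocyclic C3=CH2; the Ru carbene then loads on the less hindered methallyl olefin of borate 16 and closes onto the 2-alkylallyl olefin by [2+2]/retro-[2+2], forming C5=C6 with loss of ethene. The closest known reaction types are the Lewis-acid-catalysed allylboration of aldehydes with 2-alkoxycarbonyl allylboronates and the ring-closing metathesis of two 1,1-disubstituted olefins to tetrasubstituted cyclohexenes, run here in sequence in one flask. The carbocycle closes as a six-membered ring by metathesis; no other ring can form, because closure onto C3=CH2 would give a cyclobutene or a bridgehead alkene. C3a is set by attack of the aldehyde on the butenolide face opposite the C7a methallyl branch, and C4 by the ring-locked geometry of the allyl unit (C7a trans to CH2B), which places the aldehyde substituent equatorial in the chair and should give the anti carbinol. The step needs 1,2- rather than 1,4-addition to the enal and γ-attack at C3a, both secured by the cyclic boron transition state; the trans ring fusion that results at C7a is accepted because that centre is inverted in step 13.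

Step 11
Reactants: 17 (4S)-4-[(3aS,4S,7aS)-4-hydroxy-6-methyl-3-methylidene-2-oxo-2,3,3a,4,7,7a-hexahydro-1-benzofuran-5-yl]pentyl 2-methylpropanoate
Product: 18 (4S)-4-[(3aR,4S,7aS)-6-methyl-3-methylidene-4-(2-methylpropanoyloxy)-2-oxo-2,3,3a,4,7,7a-hexahydro-1-benzofuran-5-yl]pentyl 2-methylpropanoate
Conditions: (i-PrCO)2O, Et3N, DMAP (cat.), CH2Cl2, rt
Reagents that add atoms: isobutyric anhydride, CC(C)C(=O)OC(=O)C(C)C
Why: DMAP-catalysed acylation of the hindered allylic C4 hydroxyl with retention gives the second isobutyrate and blocks that oxygen before the lactone is reopened.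

Step 12
Reactants: 18 (4S)-4-[(3aR,4S,7aS)-6-methyl-3-methylidene-4-(2-methylpropanoyloxy)-2-oxo-2,3,3a,4,7,7a-hexahydro-1-benzofuran-5-yl]pentyl 2-methylpropanoate
Product: 19 2-[(1R,2S,6S)-6-hydroxy-4-methyl-2-(2-methylpropanoyloxy)-3-[(2S)-5-(2-methylpropanoyloxy)pentan-2-yl]cyclohex-3-en-1-yl]prop-2-enoic acid
Conditions: LiOH (1.05 equiv), THF–H2O (3:1), 0 °C; 1 M HCl to pH 4
Reagents that add atoms: lithium hydroxide, [Li+].[OH-]
Why: Saponification (BAc2) of the strained trans-fused γ-lactone, which should be more electrophilic than the two α-branched isobutyrates, with one equivalent of hydroxide; acyl–oxygen cleavage leaves C7a untouched.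

Step 13
Reactants: 19 2-[(1R,2S,6S)-6-hydroxy-4-methyl-2-(2-methylpropanoyloxy)-3-[(2S)-5-(2-methylpropanoyloxy)pentan-2-yl]cyclohex-3-en-1-yl]prop-2-enoic acid
Product: 20 (4S)-4-[(3aR,4S,7aR)-6-methyl-3-methylidene-4-(2-methylpropanoyloxy)-2-oxo-2,3,3a,4,7,7a-hexahydro-1-benzofuran-5-yl]pentyl 2-methylpropanoate (CNP0509808.1)
Conditions: PPh3, DIAD, THF, 0 °C (betaine preformed), then 19, 0 °C to rt
Reagents that add atoms: none
Why: Mitsunobu lactonisation: the C7a hydroxyl is activated as the alkoxyphosphonium ion and displaced by the carboxylate in a 5-exo-tet SN2 reaction with inversion, which turns (7aS) into the (7aR) cis-fused lactone of the target.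

Compound list
1 | acrolein | C=CC=O | starting material
2 | (2-methylallyl)magnesium chloride | C=C(C)C[Mg]Cl | starting material
3 | (−)-B-(2-methylprop-2-enyl)diisopinocampheylborane (isopinocampheyl groups from (+)-α-pinene) | C=C(C)CB([C@@H]1C[C@@H]2C[C@H]([C@H]1C)C2(C)C)[C@@H]1C[C@@H]2C[C@H]([C@H]1C)C2(C)C | intermediate
4 | (3S)-5-methylhexa-1,5-dien-3-ol | C=C[C@@H](O)CC(C)=C | intermediate
5 | 2-(bromomethyl)prop-2-enoic acid | C=C(CBr)C(=O)O | starting material
6 | (3S)-5-methylhexa-1,5-dien-3-yl 2-(bromomethyl)prop-2-enoate | C=C[C@@H](OC(=O)C(=C)CBr)CC(C)=C | intermediate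
7 | (5S)-3-(bromomethyl)-5-(2-methylprop-2-enyl)furan-2(5H)-one | O=C1O[C@@H](CC(C)=C)C=C1CBr | intermediate
8 | (5S)-5-(2-methylprop-2-enyl)-3-[(4,4,5,5-tetramethyl-1,3,2-dioxaborolan-2-yl)methyl]furan-2(5H)-one | O=C1O[C@@H](CC(C)=C)C=C1CB1OC(C)(C)C(C)(C)O1 | intermediate
9 | (S)-citronellal, (3S)-3,7-dimethyloct-6-enal | O=CC[C@@H](C)CCC=C(C)C | starting material
10 | (6S)-8,8-dimethoxy-2,6-dimethyloct-2-ene | COC(OC)C[C@@H](C)CCC=C(C)C | intermediate
11 | (4S)-6,6-dimethoxy-4-methylhexanal | COC(OC)C[C@@H](C)CCC=O | intermediate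
12 | (4S)-6,6-dimethoxy-4-methylhexan-1-ol | COC(OC)C[C@@H](C)CCCO | intermediate
13 | (4S)-6,6-dimethoxy-4-methylhexyl 2-methylpropanoate | COC(OC)C[C@@H](C)CCCOC(=O)C(C)C | intermediate
14 | (4S)-4-methyl-6-oxohexyl 2-methylpropanoate | O=CC[C@@H](C)CCCOC(=O)C(C)C | intermediate
15 | (4S)-5-formyl-4-methylhex-5-enyl 2-methylpropanoate | O=CC(=C)[C@@H](C)CCCOC(=O)C(C)C | intermediate
16 | (4S)-4-methyl-5-{(S)-[(2S,3S)-4-methylidene-2-(2-methylprop-2-enyl)-5-oxooxolan-3-yl][(4,4,5,5-tetramethyl-1,3,2-dioxaborolan-2-yl)oxy]methyl}hex-5-enyl 2-methylpropanoate | C=C1C(=O)O[C@@H](CC(C)=C)[C@@H]1[C@H](OB1OC(C)(C)C(C)(C)O1)C(=C)[C@@H](C)CCCOC(=O)C(C)C | intermediate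
17 | (4S)-4-[(3aS,4S,7aS)-4-hydroxy-6-methyl-3-methylidene-2-oxo-2,3,3a,4,7,7a-hexahydro-1-benzofuran-5-yl]pentyl 2-methylpropanoate (trans-fused lactone) | C=C1C(=O)O[C@H]2CC(C)=C([C@@H](C)CCCOC(=O)C(C)C)[C@@H](O)[C@H]12 | intermediate
18 | (4S)-4-[(3aR,4S,7aS)-6-methyl-3-methylidene-4-(2-methylpropanoyloxy)-2-oxo-2,3,3a,4,7,7a-hexahydro-1-benzofuran-5-yl]pentyl 2-methylpropanoate (C7a epimer of the target) | C=C1C(=O)O[C@H]2CC(C)=C([C@@H](C)CCCOC(=O)C(C)C)[C@@H](OC(=O)C(C)C)[C@H]12 | intermediate
19 | 2-[(1R,2S,6S)-6-hydroxy-4-methyl-2-(2-methylpropanoyloxy)-3-[(2S)-5-(2-methylpropanoyloxy)pentan-2-yl]cyclohex-3-en-1-yl]prop-2-enoic acid | C=C(C(=O)O)[C@@H]1[C@@H](O)CC(C)=C([C@@H](C)CCCOC(=O)C(C)C)[C@H]1OC(=O)C(C)C | intermediate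
20 | (4S)-4-[(3aR,4S,7aR)-6-methyl-3-methylidene-4-(2-methylpropanoyloxy)-2-oxo-2,3,3a,4,7,7a-hexahydro-1-benzofuran-5-yl]pentyl 2-methylpropanoate (CNP0509808.1) | C=C1C(=O)O[C@@H]2CC(C)=C([C@@H](C)CCCOC(=O)C(C)C)[C@@H](OC(=O)C(C)C)[C@H]12 | target

Total step count: 13. Longest linear sequence: 9 steps (steps 5 to 13, from (S)-citronellal 9).

Steps most likely to fail

The most exposed step is step 10. The ring closure to the tetrasubstituted alkene may stall, because both olefins are 1,1-disubstituted and one is flanked by two branched carbons. The Lewis acid may also move the lactone to the C4 oxygen. The fallback closes the ring by carbonyl chemistry instead of metathesis. It sets out from boronate 8 and the saturated aldehyde 14. The same Sc(OTf)3 allylboration should give the open-chain pinacol borate F1 (not isolated) and, after hydrolytic work-up, the hydroxy lactone F2. Ozonolysis of the electron-rich methallyl olefin only (Sudan red end-point, Me2S) should give the methyl ketone F3, and Dess–Martin oxidation the 1,5-diketone F4. Intramolecular aldol condensation (pyrrolidinium acetate, benzene, Dean–Stark) should then close the bicyclic enone F5, in which C5=C6 is conjugated to a C4 ketone. Luche reduction (NaBH4, CeCl3·7H2O, MeOH, −78 °C; axial hydride delivery, equatorial alcohol trans to the C3a branch) comes back to the route at 17.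

Second is step 12. Chemoselectivity may be lost through cleavage or 1,3-migration of the isobutyrates, or through conjugate addition of hydroxide to the α-methylene unit. The fallback sets out from 18 and avoids hydroxide. The strained lactone is opened with Me2AlNMe2 (from AlMe3 and Me2NH·HCl, CH2Cl2, 0 °C) to the hydroxy dimethylamide F6, which is mesylated (MsCl, Et3N) to the mesylate F7. On warming in wet MeCN with 2,6-lutidine the amide oxygen should displace the mesylate with inversion at C7a, giving the iminium lactone F8 (not isolated), which is hydrolysed in the flask. This comes back to the route at 20 and replaces steps 12 and 13.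

Third is step 13. The lactonisation may proceed with retention through the acyloxyphosphonium pathway, or E2 elimination may give the cyclohexadiene. The fallback inverts C7a by oxidation and reduction. It sets out from 19: Dess–Martin periodinane should give the keto acid F9. Its potassium carboxylate is reduced with K[BH(s-Bu)3] (THF, −78 °C; equatorial attack, axial alcohol cis to the C3a branch) to the hydroxy acid F10 (not isolated). Acidification closes the cis lactone and comes back to the route at 20.

Further compounds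
F1 | step 10 | (4S)-4-methyl-6-[(2S,3S)-4-methylidene-2-(2-methylprop-2-enyl)-5-oxooxolan-3-yl]-6-[(4,4,5,5-tetramethyl-1,3,2-dioxaborolan-2-yl)oxy]hexyl 2-methylpropanoate, (6R) at the borate carbon | C=C1C(=O)O[C@@H](CC(C)=C)[C@@H]1[C@H](OB1OC(C)(C)C(C)(C)O1)C[C@@H](C)CCCOC(=O)C(C)C
F2 | step 10 | (4S,6R)-6-hydroxy-4-methyl-6-[(2S,3S)-4-methylidene-2-(2-methylprop-2-enyl)-5-oxooxolan-3-yl]hexyl 2-methylpropanoate | C=C1C(=O)O[C@@H](CC(C)=C)[C@@H]1[C@H](O)C[C@@H](C)CCCOC(=O)C(C)C
F3 | step 10 | (4S,6R)-6-hydroxy-4-methyl-6-[(2S,3S)-4-methylidene-5-oxo-2-(2-oxopropyl)oxolan-3-yl]hexyl 2-methylpropanoate | C=C1C(=O)O[C@@H](CC(C)=O)[C@@H]1[C@H](O)C[C@@H](C)CCCOC(=O)C(C)C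
F4 | step 10 | (4S)-4-methyl-6-[(2S,3R)-4-methylidene-5-oxo-2-(2-oxopropyl)oxolan-3-yl]-6-oxohexyl 2-methylpropanoate | C=C1C(=O)O[C@@H](CC(C)=O)[C@@H]1C(=O)C[C@@H](C)CCCOC(=O)C(C)C
F5 | step 10 | (4S)-4-[(3aR,7aS)-6-methyl-3-methylidene-2,4-dioxo-2,3,3a,4,7,7a-hexahydro-1-benzofuran-5-yl]pentyl 2-methylpropanoate | C=C1C(=O)O[C@H]2CC(C)=C([C@@H](C)CCCOC(=O)C(C)C)C(=O)[C@H]12
F6 | step 12 | N,N-dimethylamide of acid 19 (hydroxy dimethylamide) | C=C(C(=O)N(C)C)[C@@H]1[C@@H](O)CC(C)=C([C@@H](C)CCCOC(=O)C(C)C)[C@H]1OC(=O)C(C)C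
F7 | step 12 | C7a methanesulfonate of F6 | C=C(C(=O)N(C)C)[C@@H]1[C@@H](OS(C)(=O)=O)CC(C)=C([C@@H](C)CCCOC(=O)C(C)C)[C@H]1OC(=O)C(C)C
F8 | step 12 | 2-(dimethyliminio) analogue of lactone 20, methanesulfonate salt | C=C1C(=[N+](C)C)O[C@@H]2CC(C)=C([C@@H](C)CCCOC(=O)C(C)C)[C@@H](OC(=O)C(C)C)[C@H]12.CS(=O)(=O)[O-]
F9 | step 13 | 2-[(1S,2S)-4-methyl-2-(2-methylpropanoyloxy)-3-[(2S)-5-(2-methylpropanoyloxy)pentan-2-yl]-6-oxocyclohex-3-en-1-yl]prop-2-enoic acid | C=C(C(=O)O)[C@@H]1C(=O)CC(C)=C([C@@H](C)CCCOC(=O)C(C)C)[C@H]1OC(=O)C(C)C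
F10 | step 13 | 2-[(1R,2S,6R)-6-hydroxy-4-methyl-2-(2-methylpropanoyloxy)-3-[(2S)-5-(2-methylpropanoyloxy)pentan-2-yl]cyclohex-3-en-1-yl]prop-2-enoic acid (C6 epimer of 19) | C=C(C(=O)O)[C@@H]1[C@H](O)CC(C)=C([C@@H](C)CCCOC(=O)C(C)C)[C@H]1OC(=O)C(C)C
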